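## Retrosynthetic overview

1. The last two steps are O2 desilylation and O8 angeloylation. They lead back to the 8-hydroxy-9-acetoxy-2-silyloxy germacranolide.
2. Key disconnection: C7–C8 and O6–C12 are cut together, giving an acyclic aldehyde that carries a 2-(oxiranyl)acrylate. In one Pd/In operation the γ-lactone closes first and the ten-membered ring closes second.
3. The 2-(oxiranyl)acrylate comes from an (E)-enal (C6) and methyl 2-(bromomethyl)acrylate. C7 acts first as a sulfur-ylide carbon and later as an allyl-metal carbon.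
4. C9–C10 comes from a (Z)-alkenyl iodide and silyloxyacetaldehyde by asymmetric Ni/Cr coupling.
5. C2–C3 comes from (Z)-3-iodobut-2-enal and a senecioate dienolate by a vinylogous Mukaiyama aldol. The Z-iodide comes from but-2-yn-1-ol.

Assumption: germacrane numbering (C1–C15) is used in the comments. The sense of induction of the three chiral mediators (steps 4, 8, 11) is assigned by analogy with their model substrates, and they are taken as purchasable.

## Route

**Step 1**
Reactants: 1 but-2-yn-1-ol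
Product: 2 (Z)-3-iodobut-2-en-1-ol
Conditions: Red-Al, THF, 0 °C to rt; EtOAc; I2, −78 to 0 °C
Reagents that add atoms: iodine, II
Why: Hydroxyl-directed trans-hydroalumination puts Al on C3 cis to the CH2O group, and iodinolysis with retention gives only the Z-iodide, which fixes the later 1(10)-Z ring olefin.

**Step 2**
Reactants: 2 (Z)-3-iodobut-2-en-1-ol
Product: 3 (Z)-3-iodobut-2-enal
Conditions: MnO2, CH2Cl2, rt
Reagents that add atoms: none
Why: Neutral MnO2 allylic oxidation gives the enal without Z/E isomerisation.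

**Step 3**
Reactants: 4 methyl 3-methylbut-2-enoate
Product: 5 tert-butyl[(1-methoxy-3-methylbuta-1,3-dien-1-yl)oxy]dimethylsilane
Conditions: LDA, THF, −78 °C; TBSCl, DMPU
Reagents that add atoms: tert-butyldimethylsilyl chloride, CC(C)(C)[Si](C)(C)Cl
Why: Kinetic γ-deprotonation and O-silylation of the extended enolate give the silyl dienol ether (silyl ketene acetal formation), whose acetal geometry is irrelevant.

**Step 4**
Reactants: 3 (Z)-3-iodobut-2-enal; 5 tert-butyl[(1-methoxy-3-methylbuta-1,3-dien-1-yl)oxy]dimethylsilane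
Product: 7 methyl (2E,5S,6Z)-5-hydroxy-7-iodo-3-methylocta-2,6-dienoate, via trichlorosilyl ether 6 (not isolated)
Conditions: SiCl4 (1.1 equiv), (S,S)-binaphthyldiamine bisphosphoramide (2 mol %), CH2Cl2, −78 °C; sat. aq NaHCO3
Reagents that add atoms: none
Why: In this Lewis-base-activated SiCl4 vinylogous Mukaiyama aldol the dienolate attacks only through its γ-CH2 on the Si face of the enal bound to the chiral silicon cation, which sets C2 (5S) and gives the 2E-enoate (any Z-isomer would lactonise and be removed).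

**Step 5**
Reactants: 7 methyl (2E,5S,6Z)-5-hydroxy-7-iodo-3-methylocta-2,6-dienoate
Product: 8 methyl (2E,5S,6Z)-5-(tert-butyldimethylsilyloxy)-7-iodo-3-methylocta-2,6-dienoate
Conditions: TBSCl, imidazole, DMF, rt
Reagents that add atoms: tert-butyldimethylsilyl chloride, CC(C)(C)[Si](C)(C)Cl
Why: Standard silyl ether formation keeps O2 distinct from O8 and O9 until the last step.

**Step 6**
Reactants: 9 (Z)-but-2-ene-1,4-diol
Product: 10 (Z)-1,4-bis(triethylsilyloxy)but-2-ene
Conditions: TESCl (2.2 equiv), imidazole, CH2Cl2, 0 °C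
Reagents that add atoms: triethylsilyl chloride, CC[Si](Cl)(CC)CC
Why: This is a routine double silylation of a cheap symmetric diol.

**Step 7**
Reactants: 10 (Z)-1,4-bis(triethylsilyloxy)but-2-ene
Product: 11 2-(triethylsilyloxy)acetaldehyde
Conditions: O3, CH2Cl2, −78 °C; Me2S
Reagents that add atoms: ozone, [O-][O+]=O
Why: Ozonolysis with reductive work-up cleaves the symmetric alkene into two equivalents of the C8–C9 aldehyde.

**Step 8**
Reactants: 8 methyl (2E,5S,6Z)-5-(tert-butyldimethylsilyloxy)-7-iodo-3-methylocta-2,6-dienoate; 11 2-(triethylsilyloxy)acetaldehyde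
Product: 12 methyl (2E,5S,6Z,8R)-5-(tert-butyldimethylsilyloxy)-8-hydroxy-3,7-dimethyl-9-(triethylsilyloxy)nona-2,6-dienoate
Conditions: CrCl2 (4 equiv), NiCl2 (2 mol %), chiral oxazoline–sulfonamide ligand (4.4 equiv), Et3N, THF, rt
Reagents that add atoms: none
Why: In this asymmetric Nozaki–Hiyama–Kishi alkenylation the trisubstituted iodoalkene couples with retention, so Z is kept, the enoate is tolerated, and the chiral Cr(III) complex selects the aldehyde face to set C9 (8R).

**Step 9**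
Reactants: 12 methyl (2E,5S,6Z,8R)-5-(tert-butyldimethylsilyloxy)-8-hydroxy-3,7-dimethyl-9-(triethylsilyloxy)nona-2,6-dienoate
Product: 13 (2E,5S,6Z,8R)-5-(tert-butyldimethylsilyloxy)-3,7-dimethyl-9-(triethylsilyloxy)nona-2,6-diene-1,8-diol
Conditions: DIBAL-H (3.5 equiv), CH2Cl2, −78 °C; Rochelle salt
Reagents that add atoms: none
Why: DIBAL-H reduces the enoate 1,2 to the allylic alcohol before any acetate is present, and both silyl ethers survive.

**Step 10**
Reactants: 13 (2E,5S,6Z,8R)-5-(tert-butyldimethylsilyloxy)-3,7-dimethyl-9-(triethylsilyloxy)nona-2,6-diene-1,8-diol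
Product: 15 (2R,3Z,5S,7E)-5-(tert-butyldimethylsilyloxy)-3,7-dimethyl-9-oxo-1-(triethylsilyloxy)nona-3,7-dien-2-yl acetate, via hydroxy enal 14 (not isolated)
Conditions: TEMPO (10 mol %), PhI(OAc)2, CH2Cl2, rt; then Ac2O, pyridine, DMAP (cat.), 0 °C
Reagents that add atoms: acetic anhydride, CC(=O)OC(C)=O
Why: The oxoammonium (TEMPO) oxidation takes the primary allylic alcohol in preference to the hindered secondary one, and acetylation in the same flask installs the final O9 acetate.

**Step 11**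
Reactants: 15 (2R,3Z,5S,7E)-5-(tert-butyldimethylsilyloxy)-3,7-dimethyl-9-oxo-1-(triethylsilyloxy)nona-3,7-dien-2-yl acetate; 16 methyl 2-(bromomethyl)acrylate; 17 (2S,5S)-2,5-dimethylthiolane
Product: 19 methyl 2-[(2R,3R)-3-{(1E,4S,5Z,7R)-7-acetoxy-4-(tert-butyldimethylsilyloxy)-2,6-dimethyl-8-(triethylsilyloxy)octa-1,5-dien-1-yl}oxiran-2-yl]acrylate, via sulfonium bromide 18 (not isolated)
Conditions: 16 + 17, MeCN, rt, 16 h; then 15, Cs2CO3, MeCN/t-BuOH 9:1, −20 to 0 °C
Reagents that add atoms: none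
Why: In this asymmetric sulfur-ylide (Corey–Chaykovsky-type) epoxidation the C2-symmetric sulfonium allylide adds 1,2 to the enal and closes to the trans-(R,R) vinyl epoxide (the (R,R)-sulfide gives (S,S)-epoxides), which sets C6, while the C7 centre is only temporary.

**Step 12**
Reactants: 19 methyl 2-[(2R,3R)-3-{(1E,4S,5Z,7R)-7-acetoxy-4-(tert-butyldimethylsilyloxy)-2,6-dimethyl-8-(triethylsilyloxy)octa-1,5-dien-1-yl}oxiran-2-yl]acrylate
Product: 20 methyl 2-[(2R,3R)-3-{(1E,4S,5Z,7R)-7-acetoxy-4-(tert-butyldimethylsilyloxy)-2,6-dimethyl-8-oxoocta-1,5-dien-1-yl}oxiran-2-yl]acrylate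
Conditions: IBX (3 equiv), DMSO, rt
Reagents that add atoms: none
Why: IBX in DMSO cleaves the primary TES ether and oxidises the freed alcohol in the same pot under near-neutral, base-free conditions, so the TBS ether, epoxide and acetate survive and the acetyl group cannot migrate.

**Step 13 (key step)**
Reactants: 20 methyl 2-[(2R,3R)-3-{(1E,4S,5Z,7R)-7-acetoxy-4-(tert-butyldimethylsilyloxy)-2,6-dimethyl-8-oxoocta-1,5-dien-1-yl}oxiran-2-yl]acrylate
Product: 22 (1(10)Z,4E,2S,6R,7R,8R,9R)-9-acetoxy-2-(tert-butyldimethylsilyloxy)-8-hydroxygermacra-1(10),4,11(13)-trien-12,6-olide (trans-lactone; C7 has the same spatial arrangement as in the target and is 7R only through CIP ranking), via allylindium butenolide 21 (not isolated)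
Conditions: Pd(PPh3)4 (10 mol %), InI (2.5 equiv), THF, rt, 20 added over 12 h (final 2 mM); 0.5 M HCl, 0 °C
Reagents that add atoms: none
Why: Proposed new method: Pd(0) binds the unhindered, electron-poor acrylate alkene and ionises only the adjacent C7–O bond of the epoxide (far faster than the hindered C9 allylic acetate); InI reduces the π-allyl-Pd to an allylindium; after π–σ–π equilibration its untouched C6 alkoxide lactonises at once onto the now cis ester, so the 6,12-olide is locked before any O8 alkoxide exists; 21 then adds through C7 to the tethered aldehyde in a chair Zimmerman–Traxler transition state, anti to the C6 side chain (6,7-trans) and with E-crotyl-type anti topology (8R), closing the ten-membered ring; the closest known reaction types are the Pd/InI umpolung of vinyl epoxides to 2-vinyl-1,3-diols, Barbier allylations with 3-(bromomethyl)furan-2(5H)-one, and intramolecular Barbier/Nozaki–Hiyama closures of ten-membered rings.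

**Step 14**
Reactants: 22 (1(10)Z,4E,2S,6R,7R,8R,9R)-9-acetoxy-2-(tert-butyldimethylsilyloxy)-8-hydroxygermacra-1(10),4,11(13)-trien-12,6-olide; 23 angelic acid
Product: 25 (1(10)Z,4E,2S,6R,7S,8R,9R)-9-acetoxy-8-angeloyloxy-2-(tert-butyldimethylsilyloxy)germacra-1(10),4,11(13)-trien-12,6-olide, via mixed anhydride 24 (not isolated)
Conditions: 23, 2,4,6-Cl3C6H2COCl, Et3N, toluene, rt; then 22, 75 °C
Reagents that add atoms: none
Why: Yamaguchi-type mixed-anhydride esterification without a nucleophilic catalyst acylates the only free hydroxyl, avoids angelate-to-tiglate isomerisation and base-induced acetyl migration, and stays well below Cope temperatures.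

**Step 15**
Reactants: 25 (1(10)Z,4E,2S,6R,7S,8R,9R)-9-acetoxy-8-angeloyloxy-2-(tert-butyldimethylsilyloxy)germacra-1(10),4,11(13)-trien-12,6-olide
Product: 26 CNP0316477.1, (1(10)Z,4E,2S,6R,7S,8R,9R)-9-acetoxy-8-angeloyloxy-2-hydroxygermacra-1(10),4,11(13)-trien-12,6-olide
Conditions: HF·pyridine, pyridine, THF, 0 °C to rt
Reagents that add atoms: none
Why: Buffered HF desilylation frees O2 without base, so there is no Michael addition to the α-methylene lactone, no acyl migration and no alkoxide-driven oxy-Cope reaction.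

## Compound list

1 | but-2-yn-1-ol | CC#CCO | starting material
2 | (Z)-3-iodobut-2-en-1-ol | OC/C=C(/C)I | intermediate
3 | (Z)-3-iodobut-2-enal | O=C/C=C(/C)I | intermediate
4 | methyl 3-methylbut-2-enoate | COC(=O)C=C(C)C | starting material
5 | tert-butyl[(1-methoxy-3-methylbuta-1,3-dien-1-yl)oxy]dimethylsilane | C=C(C)C=C(OC)O[Si](C)(C)C(C)(C)C | intermediate
6 | methyl (2E,5S,6Z)-7-iodo-3-methyl-5-(trichlorosilyloxy)octa-2,6-dienoate | COC(=O)/C=C(\C)C[C@H](O[Si](Cl)(Cl)Cl)/C=C(/C)I | intermediate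
7 | methyl (2E,5S,6Z)-5-hydroxy-7-iodo-3-methylocta-2,6-dienoate | COC(=O)/C=C(\C)C[C@H](O)/C=C(/C)I | intermediate
8 | methyl (2E,5S,6Z)-5-(tert-butyldimethylsilyloxy)-7-iodo-3-methylocta-2,6-dienoate | COC(=O)/C=C(\C)C[C@H](O[Si](C)(C)C(C)(C)C)/C=C(/C)I | intermediate
9 | (Z)-but-2-ene-1,4-diol | OC/C=C\CO | starting material
10 | (Z)-1,4-bis(triethylsilyloxy)but-2-ene | CC[Si](CC)(CC)OC/C=C\CO[Si](CC)(CC)CC | intermediate
11 | 2-(triethylsilyloxy)acetaldehyde | O=CCO[Si](CC)(CC)CC | intermediate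
12 | methyl (2E,5S,6Z,8R)-5-(tert-butyldimethylsilyloxy)-8-hydroxy-3,7-dimethyl-9-(triethylsilyloxy)nona-2,6-dienoate | COC(=O)/C=C(\C)C[C@H](O[Si](C)(C)C(C)(C)C)/C=C(/C)[C@@H](O)CO[Si](CC)(CC)CC | intermediate
13 | (2E,5S,6Z,8R)-5-(tert-butyldimethylsilyloxy)-3,7-dimethyl-9-(triethylsilyloxy)nona-2,6-diene-1,8-diol | OC/C=C(\C)C[C@H](O[Si](C)(C)C(C)(C)C)/C=C(/C)[C@@H](O)CO[Si](CC)(CC)CC | intermediate
14 | (2E,5S,6Z,8R)-5-(tert-butyldimethylsilyloxy)-8-hydroxy-3,7-dimethyl-9-(triethylsilyloxy)nona-2,6-dienal | O=C/C=C(\C)C[C@H](O[Si](C)(C)C(C)(C)C)/C=C(/C)[C@@H](O)CO[Si](CC)(CC)CC | intermediate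
15 | (2R,3Z,5S,7E)-5-(tert-butyldimethylsilyloxy)-3,7-dimethyl-9-oxo-1-(triethylsilyloxy)nona-3,7-dien-2-yl acetate | O=C/C=C(\C)C[C@H](O[Si](C)(C)C(C)(C)C)/C=C(/C)[C@@H](OC(C)=O)CO[Si](CC)(CC)CC | intermediate
16 | methyl 2-(bromomethyl)acrylate | C=C(CBr)C(=O)OC | starting material
17 | (2S,5S)-2,5-dimethylthiolane (chiral mediator, recovered) | C[C@H]1CC[C@H](C)S1 | starting material
18 | (2S,5S)-1-[2-(methoxycarbonyl)allyl]-2,5-dimethylthiolan-1-ium bromide | C=C(C(=O)OC)C[S+]1[C@@H](C)CC[C@@H]1C.[Br-] | intermediate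
19 | methyl 2-[(2R,3R)-3-{(1E,4S,5Z,7R)-7-acetoxy-4-(tert-butyldimethylsilyloxy)-2,6-dimethyl-8-(triethylsilyloxy)octa-1,5-dien-1-yl}oxiran-2-yl]acrylate | C=C(C(=O)OC)[C@H]1O[C@@H]1/C=C(\C)C[C@H](O[Si](C)(C)C(C)(C)C)/C=C(/C)[C@@H](OC(C)=O)CO[Si](CC)(CC)CC | intermediate
20 | methyl 2-[(2R,3R)-3-{(1E,4S,5Z,7R)-7-acetoxy-4-(tert-butyldimethylsilyloxy)-2,6-dimethyl-8-oxoocta-1,5-dien-1-yl}oxiran-2-yl]acrylate | C=C(C(=O)OC)[C@H]1O[C@@H]1/C=C(\C)C[C@H](O[Si](C)(C)C(C)(C)C)/C=C(/C)[C@@H](OC(C)=O)C=O | intermediate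
21 | 3-[(iodo)(methoxy)indiganylmethyl]-5-alkenylfuran-2(5H)-one bearing the C1–C5/C8–C10 chain of 20 (allylindium butenolide) | CO[In](I)CC1=C[C@H](OC1=O)/C=C(\C)C[C@H](O[Si](C)(C)C(C)(C)C)/C=C(/C)[C@@H](OC(C)=O)C=O | intermediate
22 | (1(10)Z,4E,2S,6R,7R,8R,9R)-9-acetoxy-2-(tert-butyldimethylsilyloxy)-8-hydroxygermacra-1(10),4,11(13)-trien-12,6-olide | C=C1C(=O)O[C@@H]2/C=C(\C)C[C@H](O[Si](C)(C)C(C)(C)C)/C=C(/C)[C@@H](OC(C)=O)[C@H](O)[C@@H]12 | intermediate
23 | angelic acid, (Z)-2-methylbut-2-enoic acid | C/C=C(/C)C(=O)O | starting material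
24 | angelic 2,4,6-trichlorobenzoic anhydride | C/C=C(/C)C(=O)OC(=O)c1c(Cl)cc(Cl)cc1Cl | intermediate
25 | (1(10)Z,4E,2S,6R,7S,8R,9R)-9-acetoxy-8-angeloyloxy-2-(tert-butyldimethylsilyloxy)germacra-1(10),4,11(13)-trien-12,6-olide | C=C1C(=O)O[C@@H]2/C=C(\C)C[C@H](O[Si](C)(C)C(C)(C)C)/C=C(/C)[C@@H](OC(C)=O)[C@H](OC(=O)/C(C)=C\C)[C@@H]12 | intermediate
26 | CNP0316477.1 | C=C1C(=O)O[C@@H]2/C=C(\C)C[C@H](O)/C=C(/C)[C@@H](OC(C)=O)[C@H](OC(=O)/C(C)=C\C)[C@@H]12 | target

## Step count and main risks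

Total step count: 15. Longest linear sequence: 12 (steps 1, 2, 4, 5, 8, 9, 10, 11, 12, 13, 14, 15).

**Step 13 (Pd/InI bicyclisation).** The risks are ionisation of the wrong C–O bond or of the C9 allylic acetate, protonation or oligomerisation of the allylindium, and mismatch with the C9 centre. The fallback sets out from 19 and comes back at 22. It forms the rings one at a time from a halide. MgBr2·OEt2 (Et2O, −20 °C) adds bromide SN2′ to the acrylate CH2 of 19, the epoxide opens, and the alkoxide lactonises to the isolable bromomethylbutenolide silyl ether F1. IBX in DMSO then gives the bromomethylbutenolide aldehyde F2. Slow addition of F2 to CrCl2 in THF/DMF closes C7–C8 as a separate intramolecular Nozaki–Hiyama allylation and gives 22.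

**Step 11 (asymmetric ylide epoxidation).** The risks are a modest trans/cis ratio or ee with this ester-bearing allylide, and base-induced enal isomerisation. The fallback sets out from 15 and comes back at 22. It sets C6 by carbonyl addition and builds the butenolide by metathesis. Amino-alcohol-catalysed addition of divinylzinc to 15 gives the bis-allylic alcohol F3. Acylation with 2-(bromomethyl)acryloyl chloride and pyridine gives the bromomethacrylate ester F4. Ring-closing metathesis (Grubbs II, CH2Cl2, reflux) gives the bromomethylbutenolide silyl ether F1, which goes on through the bromomethylbutenolide aldehyde F2 to 22 as above.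

**Step 8 (asymmetric Ni/Cr coupling).** The risk is low facial selectivity at C9 with this hindered Z-iodide. The fallback sets out from 8 and comes back at 12. It moves the stereocontrol from C–C bond formation to ketone reduction. Ligand-free CrCl2/NiCl2 coupling of 8 with 11 gives the C9-epimeric alcohol mixture F5. Dess–Martin oxidation gives the Z-enone F6. Reduction with (R)-Me-CBS and catecholborane (alkenyl as the large group) gives 12.

## Further compounds

F1 | step 13 | (5R)-3-(bromomethyl)-5-[(1E,4S,5Z,7R)-7-acetoxy-4-(tert-butyldimethylsilyloxy)-2,6-dimethyl-8-(triethylsilyloxy)octa-1,5-dien-1-yl]furan-2(5H)-one | BrCC1=C[C@H](OC1=O)/C=C(\C)C[C@H](O[Si](C)(C)C(C)(C)C)/C=C(/C)[C@@H](OC(C)=O)CO[Si](CC)(CC)CC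
F2 | step 13 | (5R)-3-(bromomethyl)-5-[(1E,4S,5Z,7R)-7-acetoxy-4-(tert-butyldimethylsilyloxy)-2,6-dimethyl-8-oxoocta-1,5-dien-1-yl]furan-2(5H)-one | BrCC1=C[C@H](OC1=O)/C=C(\C)C[C@H](O[Si](C)(C)C(C)(C)C)/C=C(/C)[C@@H](OC(C)=O)C=O
F3 | step 11 | (2R,3Z,5S,7E,9S)-5-(tert-butyldimethylsilyloxy)-9-hydroxy-3,7-dimethyl-1-(triethylsilyloxy)undeca-3,7,10-trien-2-yl acetate | C=C[C@H](O)/C=C(\C)C[C@H](O[Si](C)(C)C(C)(C)C)/C=C(/C)[C@@H](OC(C)=O)CO[Si](CC)(CC)CC
F4 | step 11 | 2-(bromomethyl)acrylate ester of F3 | C=C(CBr)C(=O)O[C@@H](C=C)/C=C(\C)C[C@H](O[Si](C)(C)C(C)(C)C)/C=C(/C)[C@@H](OC(C)=O)CO[Si](CC)(CC)CC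
F5 | step 8 | methyl (2E,5S,6Z)-5-(tert-butyldimethylsilyloxy)-8-hydroxy-3,7-dimethyl-9-(triethylsilyloxy)nona-2,6-dienoate, mixture of C8 epimers | COC(=O)/C=C(\C)C[C@H](O[Si](C)(C)C(C)(C)C)/C=C(/C)C(O)CO[Si](CC)(CC)CC
F6 | step 8 | methyl (2E,5S,6Z)-5-(tert-butyldimethylsilyloxy)-3,7-dimethyl-8-oxo-9-(triethylsilyloxy)nona-2,6-dienoate | COC(=O)/C=C(\C)C[C@H](O[Si](C)(C)C(C)(C)C)/C=C(/C)C(=O)CO[Si](CC)(CC)CC
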